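## Retrosynthetic overview

1. Target 17 ⇐ 16 (BCl3 frees the three phenols) ⇐ 15 (dithiane → C4 ketone). The base-sensitive flavanone carbonyl is unveiled only after all basic steps.
2. 15 ⇐ biaryl bond (C3' of the flavanone ring B to C8 of the flavone) by borylation/Suzuki coupling of aryl bromide 13 with 8-iodoflavone 3. The flavone rings are bought intact as apigenin.
3. 13 ⇐ key step: the C3–C4 bond of the flavanone half is made from a ring A acyl-anion equivalent (dianion 10 of hydroxyaryl dithiane 9) and the CH2 of (S)-aryloxirane 7. Ring C is then closed (O1–C2) by Mitsunobu inversion in the same flask.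
4. 7 ⇐ 3-bromo-4-hydroxybenzaldehyde (benzylation, Corey–Chaykovsky, hydrolytic kinetic resolution); 9 ⇐ 2-hydroxy-4,6-dimethoxybenzaldehyde.
5. Ring order: flavone rings (pre-formed) → flavanone ring C (key step) → biaryl union → unmasking.

Assumption: the biaryl axis is not configurationally stable at room temperature (as in amentoflavone), so C2 of the flavanone half is the only stereo-element to control.

## Route

Step 1
Reactants: 1 apigenin [5,7-dihydroxy-2-(4-hydroxyphenyl)-4H-chromen-4-one]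
Product: 2 5,7-dimethoxy-2-(4-methoxyphenyl)-4H-chromen-4-one
Conditions: Me2SO4 (5 equiv), K2CO3 (6 equiv), acetone, reflux, 36 h
Reagents that add atoms: dimethyl sulfate COS(=O)(=O)OC
Why: Exhaustive Williamson O-methylation of the three phenoxides, the chelated 5-OH reacting last under forcing reflux, and the 5-OMe so installed later steers iodination to C8.

Step 2
Reactants: 2 5,7-dimethoxy-2-(4-methoxyphenyl)-4H-chromen-4-one
Product: 3 8-iodo-5,7-dimethoxy-2-(4-methoxyphenyl)-4H-chromen-4-one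
Conditions: NIS (1.15 equiv), CF3CO2H (0.3 equiv), MeCN, rt, dark, 12 h
Reagents that add atoms: N-iodosuccinimide O=C1CCC(=O)N1I
Why: Electrophilic aromatic iodination of the 5,7-dimethoxy ring A, which with the 5-oxygen alkylated reacts at C8 (between O1 and 7-OMe) and not at the more hindered C6 between two methoxy groups, while the deactivated ring B stays untouched.

Step 3
Reactants: 4 3-bromo-4-hydroxybenzaldehyde
Product: 5 4-(benzyloxy)-3-bromobenzaldehyde
Conditions: BnBr (1.1 equiv), K2CO3 (1.5 equiv), DMF, 60 °C, 3 h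
Reagents that add atoms: benzyl bromide BrCc1ccccc1
Why: Williamson ether synthesis, giving a benzyl ether that survives organolithium, Mitsunobu and Suzuki conditions and is cleaved in the final BCl3 step.

Step 4
Reactants: 5 4-(benzyloxy)-3-bromobenzaldehyde
Product: 6 racemic 2-[4-(benzyloxy)-3-bromophenyl]oxirane
Conditions: Me3SI (1.3 equiv), KOH (powder, 2.5 equiv), MeCN (trace H2O), 60 °C, 3 h
Reagents that add atoms: trimethylsulfonium iodide C[S+](C)C.[I-]
Why: Corey–Chaykovsky epoxidation, in which dimethylsulfonium methylide adds to the aldehyde and the betaine closes to the terminal oxirane (racemic at this stage).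

Step 5
Reactants: 6 racemic 2-[4-(benzyloxy)-3-bromophenyl]oxirane
Product: 7 (S)-2-[4-(benzyloxy)-3-bromophenyl]oxirane
Conditions: (S,S)-(salen)Co(OAc) [salen = N,N'-bis(3,5-di-tert-butylsalicylidene)-1,2-cyclohexanediamine dianion; trivalent cobalt] (1 mol%), H2O (0.55 equiv), THF, 0 °C → rt, 18 h
Reagents that add atoms: none
Why: Jacobsen hydrolytic kinetic resolution, in which the (S,S)-cobalt salen catalyst hydrates the (R)-oxirane selectively at its CH2 and leaves the (S)-oxirane (at most 50%, ≥99% ee), whose stereocentre becomes C2 of the flavanone half.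

Step 6
Reactants: 8 2-hydroxy-4,6-dimethoxybenzaldehyde
Product: 9 2-(1,3-dithian-2-yl)-3,5-dimethoxyphenol
Conditions: HS(CH2)3SH (1.1 equiv), BF3·OEt2 (0.3 equiv), CH2Cl2, 0 °C → rt, 4 h
Reagents that add atoms: propane-1,3-dithiol SCCCS
Why: Lewis-acid-catalysed dithioacetalisation turns the aldehyde carbon into a latent acyl anion (Corey–Seebach dithiane) and at the same time into a base-stable mask for the future C4 ketone.

Step 7 (key step)
Reactants: 9 2-(1,3-dithian-2-yl)-3,5-dimethoxyphenol (1.2 equiv); 7 (S)-2-[4-(benzyloxy)-3-bromophenyl]oxirane (1.0 equiv)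
Product: 13 (2S)-2-[4-(benzyloxy)-3-bromophenyl]-5,7-dimethoxyspiro[chromane-4,2'-[1,3]dithiane], via dilithio dianion 10 (not isolated), via dilithium alkoxide 11 (not isolated), via open-chain diol 12 (not isolated)
Conditions: n-BuLi (2.05 equiv per 9), DMPU, THF, –78 → –20 °C, 2 h; 7, –78 → 0 °C, 6 h; PPTS (2 equiv per 9), –40 °C; then PPh3 (1.5 equiv), DIAD (1.5 equiv), 0 °C → rt, 3 h
Reagents that add atoms: n-butyllithium [Li]CCCC (its lithium sits in intermediates 10 and 11 only)
Why: Corey–Seebach umpolung in which the dithiane carbanion of dianion 10 (an acyl-anion equivalent of the ring A aldehyde, used without phenol protection) opens the oxirane at its unhindered CH2 and so joins a former carbonyl carbon to an epoxide carbon without touching the stereocentre, after which the (R)-benzylic alcohol 12 is closed in the same flask by intramolecular Mitsunobu etherification with SN2 inversion to (S) at C2, ionisation being held back by the meta-bromine; both stages are known reaction types run here without isolating 12.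

Step 8
Reactants: 13 (2S)-2-[4-(benzyloxy)-3-bromophenyl]-5,7-dimethoxyspiro[chromane-4,2'-[1,3]dithiane]; 3 8-iodo-5,7-dimethoxy-2-(4-methoxyphenyl)-4H-chromen-4-one
Product: 15 8-{2-(benzyloxy)-5-[(2S)-5,7-dimethoxyspiro[chromane-4,2'-[1,3]dithian]-2-yl]phenyl}-5,7-dimethoxy-2-(4-methoxyphenyl)-4H-chromen-4-one, via pinacol boronate 14 (not isolated)
Conditions: B2pin2 (1.2 equiv), KOAc (3 equiv), Pd(dppf)Cl2 (5 mol%), dioxane, 90 °C, 6 h; then 3 (1.1 equiv), Pd(OAc)2 (5 mol%), SPhos (10 mol%), K3PO4 (3 equiv), H2O, 90 °C, 12 h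
Reagents that add atoms: bis(pinacolato)diboron CC1(C)OB(OC1(C)C)B1OC(C)(C)C(C)(C)O1 (its boron and pinacol atoms sit in intermediate 14 only and are lost again on coupling)
Why: Miyaura borylation followed in the same flask by Suzuki–Miyaura coupling with the hindered 8-iodoflavone using the bulky electron-rich SPhos ligand, and because C4 is still a dithioketal there is no enolisable ketone, so aqueous base cannot open ring C by retro-oxa-Michael reaction and C2 stays (S).

Step 9
Reactants: 15 8-{2-(benzyloxy)-5-[(2S)-5,7-dimethoxyspiro[chromane-4,2'-[1,3]dithian]-2-yl]phenyl}-5,7-dimethoxy-2-(4-methoxyphenyl)-4H-chromen-4-one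
Product: 16 8-{2-(benzyloxy)-5-[(2S)-5,7-dimethoxy-4-oxochroman-2-yl]phenyl}-5,7-dimethoxy-2-(4-methoxyphenyl)-4H-chromen-4-one
Conditions: MeI (20 equiv), CaCO3 (5 equiv), MeCN/H2O 9:1, 40 °C, sealed vessel, 24 h
Reagents that add atoms: water O
Why: Alkylative dithiane hydrolysis (S-methylation, ring opening to a thionium ion, capture by water) under CaCO3-buffered near-neutral conditions that neither enolise nor ring-open the new flavanone, so C2 stays (S).

Step 10
Reactants: 16 8-{2-(benzyloxy)-5-[(2S)-5,7-dimethoxy-4-oxochroman-2-yl]phenyl}-5,7-dimethoxy-2-(4-methoxyphenyl)-4H-chromen-4-one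
Product: 17 5-hydroxy-8-{2-hydroxy-5-[(2S)-5-hydroxy-7-methoxy-4-oxochroman-2-yl]phenyl}-7-methoxy-2-(4-methoxyphenyl)-4H-chromen-4-one
Conditions: BCl3 (8 equiv), pentamethylbenzene (3 equiv), CH2Cl2, –78 °C (1 h) → 0 °C (2 h); then H2O
Reagents that add atoms: none
Why: Chelation-controlled Lewis-acid ether cleavage in which BCl3 removes the benzyl ether (cation trapped by pentamethylbenzene) and, through six-membered boron chelates with the two C4 carbonyls, only the two peri C5 methyl ethers, leaving the 7-, 7''- and 4'''-OMe groups and the C2 stereocentre untouched.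

## Compound list

1 | apigenin, 5,7-dihydroxy-2-(4-hydroxyphenyl)-4H-chromen-4-one | O=c1cc(-c2ccc(O)cc2)oc2cc(O)cc(O)c12 | starting material
2 | 5,7-dimethoxy-2-(4-methoxyphenyl)-4H-chromen-4-one | COc1ccc(-c2cc(=O)c3c(OC)cc(OC)cc3o2)cc1 | intermediate
3 | 8-iodo-5,7-dimethoxy-2-(4-methoxyphenyl)-4H-chromen-4-one | COc1ccc(-c2cc(=O)c3c(OC)cc(OC)c(I)c3o2)cc1 | intermediate
4 | 3-bromo-4-hydroxybenzaldehyde | O=Cc1ccc(O)c(Br)c1 | starting material
5 | 4-(benzyloxy)-3-bromobenzaldehyde | O=Cc1ccc(OCc2ccccc2)c(Br)c1 | intermediate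
6 | racemic 2-[4-(benzyloxy)-3-bromophenyl]oxirane | Brc1cc(C2CO2)ccc1OCc1ccccc1 | intermediate
7 | (S)-2-[4-(benzyloxy)-3-bromophenyl]oxirane | Brc1cc([C@H]2CO2)ccc1OCc1ccccc1 | intermediate
8 | 2-hydroxy-4,6-dimethoxybenzaldehyde | COc1cc(O)c(C=O)c(OC)c1 | starting material
9 | 2-(1,3-dithian-2-yl)-3,5-dimethoxyphenol | COc1cc(O)c(C2SCCCS2)c(OC)c1 | intermediate
10 | dilithio dianion of 9 (lithium phenoxide and 2-lithio-1,3-dithiane) | [Li+].[Li+].COc1cc([O-])c([C-]2SCCCS2)c(OC)c1 | intermediate (not isolated)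
11 | dilithium salt (alkoxide and phenoxide) of diol 12, (R) at the carbinol carbon | [Li+].[Li+].COc1cc([O-])c(C2(C[C@@H]([O-])c3ccc(OCc4ccccc4)c(Br)c3)SCCCS2)c(OC)c1 | intermediate (not isolated)
12 | 2-{2-[(2R)-2-[4-(benzyloxy)-3-bromophenyl]-2-hydroxyethyl]-1,3-dithian-2-yl}-3,5-dimethoxyphenol | COc1cc(O)c(C2(C[C@@H](O)c3ccc(OCc4ccccc4)c(Br)c3)SCCCS2)c(OC)c1 | intermediate (not isolated)
13 | (2S)-2-[4-(benzyloxy)-3-bromophenyl]-5,7-dimethoxyspiro[chromane-4,2'-[1,3]dithiane] | Brc1cc([C@@H]2CC3(SCCCS3)c3c(OC)cc(OC)cc3O2)ccc1OCc1ccccc1 | intermediate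
14 | (2S)-2-[4-(benzyloxy)-3-(4,4,5,5-tetramethyl-1,3,2-dioxaborolan-2-yl)phenyl]-5,7-dimethoxyspiro[chromane-4,2'-[1,3]dithiane] | CC1(C)OB(OC1(C)C)c1cc([C@@H]2CC3(SCCCS3)c3c(OC)cc(OC)cc3O2)ccc1OCc1ccccc1 | intermediate (not isolated)
15 | 8-{2-(benzyloxy)-5-[(2S)-5,7-dimethoxyspiro[chromane-4,2'-[1,3]dithian]-2-yl]phenyl}-5,7-dimethoxy-2-(4-methoxyphenyl)-4H-chromen-4-one | COc1ccc(-c2cc(=O)c3c(OC)cc(OC)c(-c4cc([C@@H]5CC6(SCCCS6)c6c(OC)cc(OC)cc6O5)ccc4OCc4ccccc4)c3o2)cc1 | intermediate
16 | 8-{2-(benzyloxy)-5-[(2S)-5,7-dimethoxy-4-oxochroman-2-yl]phenyl}-5,7-dimethoxy-2-(4-methoxyphenyl)-4H-chromen-4-one | COc1ccc(-c2cc(=O)c3c(OC)cc(OC)c(-c4cc([C@@H]5CC(=O)c6c(OC)cc(OC)cc6O5)ccc4OCc4ccccc4)c3o2)cc1 | intermediate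
17 | 5-hydroxy-8-{2-hydroxy-5-[(2S)-5-hydroxy-7-methoxy-4-oxochroman-2-yl]phenyl}-7-methoxy-2-(4-methoxyphenyl)-4H-chromen-4-one, (2S) at the flavanone C2 | COc1ccc(-c2cc(=O)c3c(O)cc(OC)c(-c4cc([C@@H]5CC(=O)c6c(O)cc(OC)cc6O5)ccc4O)c3o2)cc1 | target

## Step count and risks

Total: 10 steps. Longest linear sequence: 7 steps (4 → 5 → 6 → 7 → 13 → 15 → 16 → 17, that is steps 3, 4, 5, 7, 8, 9 and 10).

The three steps most likely to fail:

**Step 7.** The unprotected dianion 10 is hindered, electron-rich and prone to aggregation, so the epoxide opening may be slow or incomplete. The Mitsunobu closure on unpurified material could also lose some enantiopurity through benzylic ionisation. The fallback sets out from 9 and comes back at 13. The phenol is first capped (allyl bromide, K2CO3, acetone) to give 2-[2-(allyloxy)-4,6-dimethoxyphenyl]-1,3-dithiane F1. One equivalent of n-BuLi (THF, –40 °C) gives the soluble monoanion 2-lithio-2-[2-(allyloxy)-4,6-dimethoxyphenyl]-1,3-dithiane F2. This opens 7 and, after aqueous work-up and chromatography, gives (1R)-2-{2-[2-(allyloxy)-4,6-dimethoxyphenyl]-1,3-dithian-2-yl}-1-[4-(benzyloxy)-3-bromophenyl]ethanol F3. Pd(PPh3)4 with morpholine removes the allyl group to give diol 12, now isolated and checked for ee. A separate Mitsunobu reaction (PPh3, DIAD, toluene, 0 °C) closes it to 13.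

**Step 8.** The biaryl is tri-ortho-substituted, the iodide 3 can be reduced instead of coupled, and the dithiane sulfur may slow the palladium catalyst. The fallback sets out from 13 and comes back at 15. Bromine–lithium exchange (n-BuLi, THF, –78 °C) gives (2S)-2-[4-(benzyloxy)-3-lithiophenyl]-5,7-dimethoxyspiro[chromane-4,2'-[1,3]dithiane] F4. ZnCl2 converts it into the arylzinc chloride, chlorido{2-(benzyloxy)-5-[(2S)-5,7-dimethoxyspiro[chromane-4,2'-[1,3]dithian]-2-yl]phenyl}zinc F5. A base-free Negishi coupling with 3 (Pd2(dba)3, XPhos, THF, 50 °C) then forms the biaryl 15.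

**Step 10.** One Lewis acid must cleave three ethers on a flavanone that can ring-open and racemise once its carbonyl is activated, and the benzyl cation can alkylate the electron-rich rings. The fallback sets out from 16 and comes back at 17, and separates the two events. Hydrogenolysis (H2, 1 atm, Pd on carbon, EtOAc/THF) removes the benzyl group without forming a benzyl cation, giving 8-{2-hydroxy-5-[(2S)-5,7-dimethoxy-4-oxochroman-2-yl]phenyl}-5,7-dimethoxy-2-(4-methoxyphenyl)-4H-chromen-4-one F6. Anhydrous MgI2 (toluene/Et2O, 60 °C) then cleaves only the two chelated peri methyl ethers by iodide SN2 attack under much weaker Lewis acidity, giving 17.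

## Further compounds

F1 | step 7 | 2-[2-(allyloxy)-4,6-dimethoxyphenyl]-1,3-dithiane | C=CCOc1cc(OC)cc(OC)c1C1SCCCS1
F2 | step 7 | 2-lithio-2-[2-(allyloxy)-4,6-dimethoxyphenyl]-1,3-dithiane | [Li+].C=CCOc1cc(OC)cc(OC)c1[C-]1SCCCS1
F3 | step 7 | (1R)-2-{2-[2-(allyloxy)-4,6-dimethoxyphenyl]-1,3-dithian-2-yl}-1-[4-(benzyloxy)-3-bromophenyl]ethanol | C=CCOc1cc(OC)cc(OC)c1C1(C[C@@H](O)c2ccc(OCc3ccccc3)c(Br)c2)SCCCS1
F4 | step 8 | (2S)-2-[4-(benzyloxy)-3-lithiophenyl]-5,7-dimethoxyspiro[chromane-4,2'-[1,3]dithiane] | [Li]c1cc([C@@H]2CC3(SCCCS3)c3c(OC)cc(OC)cc3O2)ccc1OCc1ccccc1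
F5 | step 8 | chlorido{2-(benzyloxy)-5-[(2S)-5,7-dimethoxyspiro[chromane-4,2'-[1,3]dithian]-2-yl]phenyl}zinc | Cl[Zn]c1cc([C@@H]2CC3(SCCCS3)c3c(OC)cc(OC)cc3O2)ccc1OCc1ccccc1
F6 | step 10 | 8-{2-hydroxy-5-[(2S)-5,7-dimethoxy-4-oxochroman-2-yl]phenyl}-5,7-dimethoxy-2-(4-methoxyphenyl)-4H-chromen-4-one | COc1ccc(-c2cc(=O)c3c(OC)cc(OC)c(-c4cc([C@@H]5CC(=O)c6c(OC)cc(OC)cc6O5)ccc4O)c3o2)cc1
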